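# Proposed total synthesis of pestallic acid J (24)

## Structural features

Pestallic acid J (24) has one ring, a cyclohex-2-en-1-one in which all six carbons are substituted. C1 is the ketone and C2 carries an (E)-hept-1-enyl chain (C1'–C7') with an acetoxy group at C6'. C3 carries the hydroxymethyl carbon C7, C4 and C5 carry secondary hydroxyls, and C6 carries an (E)-3-carboxybut-2-enyl chain (C1''–C4''). The tetrasubstituted C2=C3 alkene forms, with C1'=C2', a diene that is cross-conjugated to the C1 carbonyl.

Three stereocentres stand side by side: C4 (R), C5 (S) and C6 (R), with both hydroxyls and the C1'' methylene on the same ring face. The fourth, C6' (R), lies five bonds from the ring and cannot be relayed from it.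

The C5 hydroxyl is β to the ketone and C6–H is acidic, so base or strong acid can expel water, and the resulting dienone tautomerises to a hydroquinone. The same C6–H makes the C6 configuration labile, and the secondary acetate beside a free acid and three free hydroxyls rules out a basic or hydridic last step.

The skeleton itself is easy to assemble. The real difficulty is the absolute configuration of a cis-diol on a ring one dehydration away from an arene, and the placing of the C6 chain on the more crowded face.

The key step exploits the array C1(=O)–C2=C3–C4(OH)–C5(OH)–C6H2. This array is the keto tautomer of a meta-substituted phenol that has taken up two hydroxyls on its C4–C5 edge. A purchased arene with a halogen at C3 therefore already holds the ring, the ketone position and the alkene position.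

## Logic of the disconnections

**24 ⇒ 23.** No skeletal bond is cut. The O–C(tert-butyl) bond of the ester, the O–Si bond at C7 and the two ketal C–O bonds at C4/C5 are restored. All three masks are chosen to fall in one aqueous acid treatment, which the acetate tolerates. The gain is that the free acid and triol never meet base, palladium or ruthenium. The demand is an exposure short and cold enough not to enolise C1/C6 or ionise the allylic C4–O bond.

**23 ⇒ 21 (through 22).** The bond cut is C6–H. The crowded 6R configuration is traced back to the planar enolate 22, which can be made from either C6 epimer. Every earlier step is thereby freed from C6 stereocontrol, and only one step follows the setting of this labile centre. The demand is selective deprotonation at C6 and delivery of the proton from the face opposite the ketal.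

**21 ⇒ 13 + 20.** The C2–C1' bond between two sp2 carbons is cut. This splits the molecule into ring and side chain at the point of highest convergence. The E geometry of C1'=C2' then comes from 20 rather than from the bond-forming event. The demand is a coupling that runs at room temperature on a hindered tetrasubstituted vinyl iodide without prolonged enolising conditions.

**20 ⇒ 18 + 19; 18 ⇒ 17 ⇒ 14 + 15.** The C1'=C2' alkene is cut by a metathesis transform, then the acetyl C–O bond, then C4'–C5'. The remote C6' centre is bought in 14 and never touched, because the nucleophile attacks the unsubstituted epoxide carbon. The demand is E selectivity in the metathesis, which the bulky boronate supports.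

**13 ⇒ 11 + 12.** The C2''=C3'' alkene is cut. A γ-bromo enoate electrophile would save one linear step. It would also offer the enolate a Michael acceptor, with conjugate addition and cyclopropane closure as escape routes, and it would need two steps of its own. A plain allyl group followed by metathesis is safer and shorter overall. The demand is that no other alkene in 11 is metathesis-active, which holds because C2=C3 is tetrasubstituted.

**11 ⇒ 8 + 9 (through 10).** The C6–C1'' bond is cut next to the ketone, its natural nucleophilic position. It is done before any ester or acetate is present, so the base meets only one acidic site class. The demand is that alkylation outruns loss of the C5 oxygen from 10.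

**8 ⇒ 7.** The C2–I bond is cut. Iodination is placed where C2=C3 is the only alkene in the molecule, which removes chemoselectivity questions. The demand is a reagent that works although the β-carbon C3 is fully substituted.

**7 ⇒ 6 ⇒ 4 + 5.** The O–Si bond is cut, then C3–C7. The iodine that steered the enzyme becomes the leaving group of a neutral cross-coupling, so it is used twice. The demand is transfer of the oxygenated methylene in preference to butyl.

**4 ⇒ 3 ⇒ 1 (through 2).** The ketal is removed, then the C4–O and C5–O bonds are cut. The target ring collapses to a flat, achiral, purchased arene. Two stereocentres, the ketone and the alkene arise in one operation. The demand is edge and face selectivity, which no small-molecule reagent offers and the enzyme pocket does.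

## Other disconnections considered

**Alternative 1:** The cut removes C2=C3 and C1'=C2' together and leads to the acyclic 1,7-enyne A2 and the alkene 18. In the forward sense a ruthenium alkylidene loaded from 18 adds to the terminal alkyne of A2. The C2 vinylcarbene so formed then closes on the C3 methylidene to give the cyclohexenol A1.

- *In its favour:* ring, tetrasubstituted alkene and diene come from one catalytic step without halogenation or palladium. C1 stays a carbinol, so C6 cannot epimerise and the C5 oxygen cannot leave by E1cB until a late oxidation. On the handling of C6 this plan is better than the chosen one.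
- *Against it:* the catalyst must load on 18 and not on the alkenes of A2. The geometry of C1'=C2' is not dictated by the mechanism of enyne metathesis, whereas the chosen coupling only transfers a preformed E alkene. Closure of a vinylcarbene on a 1,1-disubstituted alkene next to a ketal is a slow way to a tetrasubstituted alkene.
- *Step economy:* A2 holds four contiguous stereocentres (C1, C6, C5, C4) that must be built in open-chain form. This is estimated to cost more steps than the whole chosen ring sequence.
- *Equal point:* the end game (oxidation apart) and the lability of the final enone are the same in both plans.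

**Alternative 2:** The cut removes C4–C5 and C1–C6. The forward step is an endo [4+2] cycloaddition of the dioxine diene A4 with Lewis-acid-bound cyclobutenone A5, giving the tricyclic ketone A3.

- *In its favour:* suprafacial addition and the endo rule place the C4 oxygen, the C5 acyl carbon and the C6 methylene on one face in a single step. Baeyer–Villiger insertion with retention then gives the C5 oxygen, and lactone reduction with Wittig olefination gives the C6 chain without any enolate. For the relative configuration of the triad, and of C6 in particular, this is clearly better than the chosen plan.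
- *Against it:* absolute control would depend on a chiral Lewis acid for a volatile, polymerisable dienophile and an acid-labile enol-acetal diene. The chosen plan takes absolute control from the enzyme.
- *Remaining work:* in A3 C1 is still a methylene and C2 still a CH. A regioselective allylic oxidation therefore remains, followed by the same α-halogenation and coupling on a β-substituted enone as in the chosen plan (an equal point). Once C1 is a ketone, C6 is as labile as in the chosen plan.
- *Step economy:* the step count after A3 is estimated to be higher than that after 3.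

**Alternative 3:** The cut removes the C5–O and C6–O bonds of the epoxyquinone A6, which leads to the fully substituted quinone A7. In the forward sense a hydroperoxide anion paired with a chiral ammonium cation adds to C5, and the enolate closes at C6.

- *In its favour:* the plan follows a plausible biogenesis. All three side chains are attached by arene chemistry, and convergence is equal to or better than in the chosen plan.
- *Against it (downstream selectivity):* both oxirane carbons are α to a carbonyl, so reductive opening must choose C6–O over C5–O. The C4 ketone must then be reduced in preference to C1 and from the right face.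
- *Against it (C6):* in A6 the C6 chain lies on the face opposite the oxirane oxygen. The target configuration therefore has to be made by protonation of an enolate here too, the same problem as in step 12 but without a ketal to bias the faces.
- *Against it (substrate):* face selectivity by ion pairing on a trisubstituted quinone is less secure mechanistically than an enzyme pocket. A 1-alkenyl quinone is prone to tautomerisation and electrocyclisation, and basic peroxide endangers the acetate.
- *Step economy:* the total is estimated as similar or longer.

Key step: step 1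

Remark on the chemistry: the ring locants C1–C6 of 24 are used for all intermediates. The C4 descriptor changes from S to R when carbon replaces iodine at C3, without any spatial change. A toluene dioxygenase strain that lacks diol dehydrogenase activity is taken to be an available biocatalyst.

## Steps

**Step 1**
Reactants: 1 3-iodophenol
Product: 3 (4S,5S)-4,5-dihydroxy-3-iodocyclohex-2-en-1-one, via dienol triol 2 (not isolated)
Conditions: Pseudomonas putida UV4 whole cells (toluene dioxygenase), glucose, air, phosphate buffer pH 7, 30 °C, 1 fed in portions; NaCl, EtOAc extraction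
Reagents that add atoms: dioxygen O=O
Why: This is an enzymatic dearomatising cis-dihydroxylation by a Rieske non-haem iron dioxygenase, the reaction type known for halobenzenes and for meta-substituted phenols. Electrons from NADH reach the mononuclear iron through the [2Fe–2S] cluster, O2 is bound and reduced there, and both oxygen atoms pass to the same face of one arene edge, which is why the two new C–O bonds can only be cis. No ring is closed. Iodine, the largest substituent, sits in the hydrophobic part of the pocket and brings an ortho/meta edge over the iron; of the two such edges C2–C1 already bears the phenolic oxygen, so C4–C5 is the edge that gives a stable diol. The same binding mode presents a single enantioface and sets C4 (S) and C5 (S) in 3, which are the 4R,5S centres of 24. The first product 2 is a dienol that ketonises by protonation at C6 to the conjugated enone 3, which fixes the C1 ketone and the C2=C3 alkene. The step needs edge selectivity, face selectivity and survival of a product that can dehydrate to an iodohydroquinone; the pocket secures the first two, and a strain without diol dehydrogenase, neutral pH and prompt extraction serve the third.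

**Step 2**
Reactants: 3 (4S,5S)-4,5-dihydroxy-3-iodocyclohex-2-en-1-one
Product: 4 (4S,5S)-3-iodo-4,5-(isopropylidenedioxy)cyclohex-2-en-1-one
Conditions: Me2C(OMe)2, PPTS (cat.), CH2Cl2, 0 °C to rt
Reagents that add atoms: 2,2-dimethoxypropane COC(C)(C)OC
Why: Acid-catalysed transketalisation closes the dioxolane on the cis-1,2-diol, and the weak acid and low temperature keep the β-hydroxy ketone from dehydrating. No stereocentre is touched, and the ketal later shields one ring face.

**Step 3**
Reactants: 4 (4S,5S)-3-iodo-4,5-(isopropylidenedioxy)cyclohex-2-en-1-one; 5 (tributylstannyl)methanol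
Product: 6 (4R,5S)-3-(hydroxymethyl)-4,5-(isopropylidenedioxy)cyclohex-2-en-1-one
Conditions: Pd(PPh3)4 (5 mol %), 1,4-dioxane, 80 °C
Reagents that add atoms: none
Why: In this Stille coupling the β-iodoenone behaves as a vinylogous acyl iodide and adds readily to Pd(0), and the α-oxygenated methylene of 5 is transferred in preference to butyl. The medium is neutral, so C6–H is not enolised and the C5 oxygen stays in place.

**Step 4**
Reactants: 6 (4R,5S)-3-(hydroxymethyl)-4,5-(isopropylidenedioxy)cyclohex-2-en-1-one
Product: 7 (4R,5S)-3-[(tert-butyldimethylsilyloxy)methyl]-4,5-(isopropylidenedioxy)cyclohex-2-en-1-one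
Conditions: TBSCl, imidazole, CH2Cl2, 0 °C
Reagents that add atoms: tert-butyldimethylsilyl chloride CC(C)(C)[Si](C)(C)Cl
Why: Standard silylation of a primary alcohol protects it from the iodine(III) oxidant of step 5 and from the bases of steps 6 and 12. The silyl ether falls in the same acid treatment as the ketal and the tert-butyl ester.

**Step 5**
Reactants: 7 (4R,5S)-3-[(tert-butyldimethylsilyloxy)methyl]-4,5-(isopropylidenedioxy)cyclohex-2-en-1-one
Product: 8 (4R,5S)-3-[(tert-butyldimethylsilyloxy)methyl]-2-iodo-4,5-(isopropylidenedioxy)cyclohex-2-en-1-one
Conditions: I2, PhI(OCOCF3)2, pyridine, CH2Cl2, rt, dark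
Reagents that add atoms: iodine II
Why: Electrophilic α-iodination of an enone by the acyl hypoiodite made in the flask, followed by pyridine-assisted loss of the C2 proton, is known for β-alkyl cyclohexenones. It is preferred here because the amine-catalysed (Baylis–Hillman-type) iodination needs an unhindered β-carbon, which C3 is not. At this stage C2=C3 is the only alkene present.

**Step 6**
Reactants: 8 (4R,5S)-3-[(tert-butyldimethylsilyloxy)methyl]-2-iodo-4,5-(isopropylidenedioxy)cyclohex-2-en-1-one; 9 allyl iodide
Product: 11 (4R,5S,6S)-6-allyl-3-[(tert-butyldimethylsilyloxy)methyl]-2-iodo-4,5-(isopropylidenedioxy)cyclohex-2-en-1-one (allyl trans to the C5 oxygen), via lithium dienolate 10 (not isolated)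
Conditions: LiHMDS (1.05 equiv), THF, −78 °C; 9 (3 equiv), DMPU, −78 to −50 °C; pH 7 buffer
Reagents that add atoms: lithium hexamethyldisilazide [Li]N([Si](C)(C)C)[Si](C)(C)C (its lithium stays only in 10)
Why: Kinetic α'-deprotonation of the enone gives the cross-conjugated enolate 10, and SN2 alkylation by the very reactive allyl iodide at low temperature should outrun expulsion of the C5 oxygen. The electrophile approaches the face opposite the dioxolane and gives 6S, a provisional configuration that step 12 resets.

**Step 7**
Reactants: 11 (4R,5S,6S)-6-allyl-3-[(tert-butyldimethylsilyloxy)methyl]-2-iodo-4,5-(isopropylidenedioxy)cyclohex-2-en-1-one; 12 tert-butyl methacrylate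
Product: 13 (4R,5S,6S)-6-[(E)-3-(tert-butoxycarbonyl)but-2-enyl]-3-[(tert-butyldimethylsilyloxy)methyl]-2-iodo-4,5-(isopropylidenedioxy)cyclohex-2-en-1-one
Conditions: Hoveyda–Grubbs II (5 mol %), 12 (10 equiv), CH2Cl2, 40 °C
Reagents that add atoms: none
Why: Olefin cross metathesis of a terminal alkene with a methacrylate, which hardly homodimerises, is a known route to trisubstituted enoates. The reversible process favours the E isomer, with the ester trans to the chain. The tetrasubstituted iodoalkene is inert and the medium is neutral.

**Step 8**
Reactants: 14 (R)-propylene oxide; 15 but-3-enylmagnesium bromide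
Product: 17 (R)-hept-6-en-2-ol, via bromomagnesium alkoxide 16 (not isolated)
Conditions: CuI (10 mol %), THF, −30 to 0 °C; aqueous work-up
Reagents that add atoms: none
Why: Copper-catalysed Grignard opening of a terminal epoxide occurs by SN2 attack at the unsubstituted carbon. The stereocentre takes no part, so the R configuration of 14 becomes C6' (R).

**Step 9**
Reactants: 17 (R)-hept-6-en-2-ol
Product: 18 (R)-hept-6-en-2-yl acetate
Conditions: Ac2O, pyridine, DMAP (cat.), CH2Cl2, 0 °C to rt
Reagents that add atoms: acetic anhydride CC(=O)OC(C)=O
Why: O-Acylation leaves the C–O bond of the carbinol intact, so the configuration is retained. The acetate of the target is thus in place before the fragments are joined.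

**Step 10**
Reactants: 18 (R)-hept-6-en-2-yl acetate; 19 vinylboronic acid pinacol ester
Product: 20 (R,E)-7-(4,4,5,5-tetramethyl-1,3,2-dioxaborolan-2-yl)hept-6-en-2-yl acetate
Conditions: Grubbs II (3 mol %), 19 (2 equiv), CH2Cl2, 40 °C
Reagents that add atoms: none
Why: Cross metathesis of a terminal alkene with a vinyl boronate is a known route to (E)-alkenyl boronates, and the bulk of the pinacol boronate favours the E isomer. The acetate and C6' are remote and untouched.

**Step 11**
Reactants: 13 (4R,5S,6S)-6-[(E)-3-(tert-butoxycarbonyl)but-2-enyl]-3-[(tert-butyldimethylsilyloxy)methyl]-2-iodo-4,5-(isopropylidenedioxy)cyclohex-2-en-1-one; 20 (R,E)-7-(4,4,5,5-tetramethyl-1,3,2-dioxaborolan-2-yl)hept-6-en-2-yl acetate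
Product: 21 (4R,5S,6S)-2-[(1E,6R)-6-acetoxyhept-1-enyl]-6-[(E)-3-(tert-butoxycarbonyl)but-2-enyl]-3-[(tert-butyldimethylsilyloxy)methyl]-4,5-(isopropylidenedioxy)cyclohex-2-en-1-one
Conditions: Pd(dppf)Cl2·CH2Cl2 (5 mol %), AsPh3 (10 mol %), aq K3PO4, THF, rt, degassed
Reagents that add atoms: none
Why: Suzuki–Miyaura coupling of an α-iodoenone with an alkenyl boronate proceeds with retention at both sp2 carbons, so the E geometry of 20 is carried into the diene. The iodide allows room temperature, which spares the acetate and limits enolisation. Any drift at C6 is harmless because step 12 erases it.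

**Step 12**
Reactants: 21 (4R,5S,6S)-2-[(1E,6R)-6-acetoxyhept-1-enyl]-6-[(E)-3-(tert-butoxycarbonyl)but-2-enyl]-3-[(tert-butyldimethylsilyloxy)methyl]-4,5-(isopropylidenedioxy)cyclohex-2-en-1-one
Product: 23 the (4R,5S,6R) epimer of 21 (C6 chain cis to both ring oxygens), via lithium dienolate 22 (not isolated)
Conditions: LiHMDS (1.5 equiv), THF, −78 to −45 °C; 2,6-di-tert-butyl-4-methylphenol (5 equiv), THF, −78 °C; AcOH, −78 °C
Reagents that add atoms: lithium hexamethyldisilazide [Li]N([Si](C)(C)C)[Si](C)(C)C (its lithium stays only in 22)
Why: This is deprotonation followed by kinetic protonation of an enolate, the classical way to a contra-thermodynamic α-epimer. In 22 the atoms C6, C1, C2 and C3 are coplanar and the dioxolane covers one face, so the bulky phenol should reach C6 only from the other face and push the C1'' chain cis to the ring oxygens (6R). The silazide is chosen because it discriminates for the ketone, and any acetate enolate that forms is returned unchanged by the quench.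

**Step 13**
Reactants: 23 (4R,5S,6R)-2-[(1E,6R)-6-acetoxyhept-1-enyl]-6-[(E)-3-(tert-butoxycarbonyl)but-2-enyl]-3-[(tert-butyldimethylsilyloxy)methyl]-4,5-(isopropylidenedioxy)cyclohex-2-en-1-one
Product: 24 pestallic acid J
Conditions: TFA/H2O 9:1, 0 °C to rt; co-evaporation with toluene, no basic work-up
Reagents that add atoms: none
Why: Acidolysis cleaves the tert-butyl ester by alkyl–oxygen fission, hydrolyses the ketal and removes the primary silyl ether in one operation, while a secondary acetate is stable to aqueous trifluoroacetic acid. No C–O bond at a stereocentre is broken, and the short cold exposure is meant to stay below the threshold for enolisation at C6.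

## Compound list

| No. | Name | SMILES | Role |
|---|---|---|---|
| 1 | 3-iodophenol | Oc1cccc(I)c1 | starting material |
| 2 | (1S,2S)-3-iodocyclohexa-3,5-diene-1,2,5-triol | OC1=C[C@H](O)[C@H](O)C(I)=C1 | intermediate |
| 3 | (4S,5S)-4,5-dihydroxy-3-iodocyclohex-2-en-1-one | O=C1C=C(I)[C@@H](O)[C@@H](O)C1 | intermediate |
| 4 | (4S,5S)-3-iodo-4,5-(isopropylidenedioxy)cyclohex-2-en-1-one | O=C1C=C(I)[C@H]2OC(C)(C)O[C@H]2C1 | intermediate |
| 5 | (tributylstannyl)methanol | CCCC[Sn](CCCC)(CCCC)CO | starting material |
| 6 | (4R,5S)-3-(hydroxymethyl)-4,5-(isopropylidenedioxy)cyclohex-2-en-1-one | O=C1C=C(CO)[C@H]2OC(C)(C)O[C@H]2C1 | intermediate |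
| 7 | (4R,5S)-3-[(tert-butyldimethylsilyloxy)methyl]-4,5-(isopropylidenedioxy)cyclohex-2-en-1-one | O=C1C=C(CO[Si](C)(C)C(C)(C)C)[C@H]2OC(C)(C)O[C@H]2C1 | intermediate |
| 8 | (4R,5S)-3-[(tert-butyldimethylsilyloxy)methyl]-2-iodo-4,5-(isopropylidenedioxy)cyclohex-2-en-1-one | O=C1C(I)=C(CO[Si](C)(C)C(C)(C)C)[C@H]2OC(C)(C)O[C@H]2C1 | intermediate |
| 9 | allyl iodide | C=CCI | starting material |
| 10 | lithium dienolate of 8 (C1–OLi, C1=C6, C2=C3) | [Li]OC1=C[C@@H]2OC(C)(C)O[C@@H]2C(CO[Si](C)(C)C(C)(C)C)=C1I | intermediate |
| 11 | (4R,5S,6S)-6-allyl-3-[(tert-butyldimethylsilyloxy)methyl]-2-iodo-4,5-(isopropylidenedioxy)cyclohex-2-en-1-one | O=C1C(I)=C(CO[Si](C)(C)C(C)(C)C)[C@H]2OC(C)(C)O[C@H]2[C@@H]1CC=C | intermediate |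
| 12 | tert-butyl methacrylate | C=C(C)C(=O)OC(C)(C)C | starting material |
| 13 | (4R,5S,6S)-6-[(E)-3-(tert-butoxycarbonyl)but-2-enyl]-3-[(tert-butyldimethylsilyloxy)methyl]-2-iodo-4,5-(isopropylidenedioxy)cyclohex-2-en-1-one | O=C1C(I)=C(CO[Si](C)(C)C(C)(C)C)[C@H]2OC(C)(C)O[C@H]2[C@@H]1C/C=C(\C)C(=O)OC(C)(C)C | intermediate |
| 14 | (R)-propylene oxide | C[C@@H]1CO1 | starting material |
| 15 | but-3-enylmagnesium bromide | C=CCC[Mg]Br | starting material |
| 16 | bromomagnesium (R)-hept-6-en-2-olate | C[C@@H](O[Mg]Br)CCCC=C | intermediate |
| 17 | (R)-hept-6-en-2-ol | C[C@@H](O)CCCC=C | intermediate |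
| 18 | (R)-hept-6-en-2-yl acetate | CC(=O)O[C@H](C)CCCC=C | intermediate |
| 19 | vinylboronic acid pinacol ester | C=CB1OC(C)(C)C(C)(C)O1 | starting material |
| 20 | (R,E)-7-(4,4,5,5-tetramethyl-1,3,2-dioxaborolan-2-yl)hept-6-en-2-yl acetate | CC(=O)O[C@H](C)CCC/C=C/B1OC(C)(C)C(C)(C)O1 | intermediate |
| 21 | fully protected dienone, (4R,5S,6S), C6 chain trans to the ring oxygens | CC(=O)O[C@H](C)CCC/C=C/C1=C(CO[Si](C)(C)C(C)(C)C)[C@H]2OC(C)(C)O[C@H]2[C@H](C/C=C(\C)C(=O)OC(C)(C)C)C1=O | intermediate |
| 22 | lithium dienolate of 21 (C1–OLi, C1=C6) | CC(=O)O[C@H](C)CCC/C=C/C1=C(CO[Si](C)(C)C(C)(C)C)[C@H]2OC(C)(C)O[C@H]2C(C/C=C(\C)C(=O)OC(C)(C)C)=C1O[Li] | intermediate |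
| 23 | fully protected dienone, (4R,5S,6R), all-cis | CC(=O)O[C@H](C)CCC/C=C/C1=C(CO[Si](C)(C)C(C)(C)C)[C@H]2OC(C)(C)O[C@H]2[C@@H](C/C=C(\C)C(=O)OC(C)(C)C)C1=O | intermediate |
| 24 | pestallic acid J | CC(=O)O[C@H](C)CCC/C=C/C1=C(CO)[C@@H](O)[C@@H](O)[C@@H](C/C=C(\C)C(=O)O)C1=O | target |

## Step count and least certain steps

Total: 13 steps. Longest linear sequence: 10 steps (steps 1–7 and 11–13). The side-chain branch (steps 8–10) joins at step 11.

**Step 1 (key step).**
- *Risk:* low conversion because the phenol is toxic to the cells. The dienol or the enone diol can also be lost by dehydration back to the aromatic level, or by further oxidation in the broth.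
- *Fallback:* it sets out from 1 and masks the phenol, so that the dearomatised product is a stable enol ether instead of a dienol that must tautomerise.
  - O-Methylation (MeI, K2CO3, acetone) gives 3-iodoanisole F1.
  - The same dioxygenase should oxidise the only free ortho/meta edge next to iodine, giving (1S,2S)-3-iodo-5-methoxycyclohexa-3,5-diene-1,2-diol F2.
  - Ketalisation as in step 2 gives its acetonide F3.
  - Aqueous oxalic acid in THF hydrolyses the enol ether by protonation at C6, which comes back to the route at 4.

**Step 5.**
- *Risk:* sluggish iodination, because C3 is fully substituted and the alkene is made electron-poor by two allylic oxygens. A slow reaction leaves time for enolisation towards C6 with iodination there, and for loss of the silyl group.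
- *Fallback:* it sets out from 7 and uses addition–elimination instead of hypoiodite chemistry.
  - Bromine in CH2Cl2 at −78 °C followed by triethylamine (addition across C2=C3, then dehydrobromination) gives the 2-bromo enone F4.
  - The procedure of step 6 takes F4 through its lithium dienolate F5 to the 6-allyl bromo enone F6.
  - The procedure of step 7 gives the enoate F7.
  - Coupling of F7 with 20 under an electron-rich biaryl phosphine catalyst (Pd(OAc)2, SPhos, K3PO4) comes back to the route at 21.

**Step 6.**
- *Risk:* expulsion of the C5 ketal oxygen from the enolate with subsequent aromatisation, and proton exchange between product and enolate that leads to double allylation.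
- *Fallback:* it sets out from 7, before iodine is present, and makes the C6–C1'' bond under neutral palladium catalysis.
  - NaHMDS/TMEDA gives the sodium dienolate F8, which allyl chloroformate traps at once at −78 °C on oxygen as the allyl enol carbonate F9.
  - Pd(PPh3)4 in THF at rt brings about decarboxylative (Tsuji) allylation to the 6-allyl enone F10.
  - Cross metathesis with 12 as in step 7 gives the enoate F11.
  - Iodination as in step 5 comes back to the route at 13.

**Step 12.**
- *Risk (deprotonation):* the C6–H to be removed lies on the ketal-shielded face, while the acetate methyl is freely accessible, so deprotonation may be incomplete or unselective.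
- *Risk (side reactions):* warming to force deprotonation invites loss of the C5 oxygen. γ-Deprotonation of the enoate would lead to deconjugation on quenching.
- *Risk (selectivity):* protonation through the enol would erode face selectivity.
- *Fallback:* it sets out from 11, which has neither ester nor acetate, and sets C6 earlier.
  - LiHMDS or LDA at −78 °C gives the lithium dienolate F12.
  - The same hindered phenol gives the 6R (cis) allyl ketone F13.
  - Neutral cross metathesis with 12 gives the cis enoate F14.
  - A silver(I) oxide-promoted Suzuki coupling with 20 at rt, without an enolising base, comes back to the route at 23.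

**Step 13.**
- *Risk:* the acid exposure that the tert-butyl ester needs may be long enough for ionisation of the allylic C4–O bond, dehydration towards the arene, or acid-catalysed epimerisation at C6.
- *Fallback:* it sets out from 11 and separates ester cleavage from acid.
  - Cross metathesis with 2-(trimethylsilyl)ethyl methacrylate F15 (from methacryloyl chloride and 2-(trimethylsilyl)ethanol) gives the silylethyl ester F16.
  - Step 11 gives the coupled dienone F17.
  - Step 12 takes F17 through its lithium dienolate F18 to the all-cis ester F19.
  - TASF in DMF at 0 °C removes the silylethyl ester and the silyl ether to give the acetonide acid F20.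
  - Aqueous acetic acid or an acidic ion-exchange resin then hydrolyses only the ketal, which comes back at 24.

## Further compounds

F1 | step 1 | 3-iodoanisole | COc1cccc(I)c1
F2 | step 1 | (1S,2S)-3-iodo-5-methoxycyclohexa-3,5-diene-1,2-diol | COC1=C[C@H](O)[C@H](O)C(I)=C1
F3 | step 1 | acetonide of F2 | COC1=C[C@@H]2OC(C)(C)O[C@@H]2C(I)=C1
F4 | step 5 | (4R,5S)-2-bromo-3-[(tert-butyldimethylsilyloxy)methyl]-4,5-(isopropylidenedioxy)cyclohex-2-en-1-one | O=C1C(Br)=C(CO[Si](C)(C)C(C)(C)C)[C@H]2OC(C)(C)O[C@H]2C1
F5 | step 5 | lithium dienolate of F4 | [Li]OC1=C[C@@H]2OC(C)(C)O[C@@H]2C(CO[Si](C)(C)C(C)(C)C)=C1Br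
F6 | step 5 | (4R,5S,6S)-6-allyl-2-bromo analogue of 11 | O=C1C(Br)=C(CO[Si](C)(C)C(C)(C)C)[C@H]2OC(C)(C)O[C@H]2[C@@H]1CC=C
F7 | step 5 | 2-bromo analogue of 13 | O=C1C(Br)=C(CO[Si](C)(C)C(C)(C)C)[C@H]2OC(C)(C)O[C@H]2[C@@H]1C/C=C(\C)C(=O)OC(C)(C)C
F8 | step 6 | sodium dienolate of 7 | [Na]OC1=C[C@@H]2OC(C)(C)O[C@@H]2C(CO[Si](C)(C)C(C)(C)C)=C1
F9 | step 6 | allyl enol carbonate of 7 | C=CCOC(=O)OC1=C[C@@H]2OC(C)(C)O[C@@H]2C(CO[Si](C)(C)C(C)(C)C)=C1
F10 | step 6 | (4R,5S,6S)-6-allyl-3-[(tert-butyldimethylsilyloxy)methyl]-4,5-(isopropylidenedioxy)cyclohex-2-en-1-one | O=C1C=C(CO[Si](C)(C)C(C)(C)C)[C@H]2OC(C)(C)O[C@H]2[C@@H]1CC=C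
F11 | step 6 | 2-unsubstituted analogue of 13 | O=C1C=C(CO[Si](C)(C)C(C)(C)C)[C@H]2OC(C)(C)O[C@H]2[C@@H]1C/C=C(\C)C(=O)OC(C)(C)C
F12 | step 12 | lithium dienolate of 11 | [Li]OC1=C(CC=C)[C@@H]2OC(C)(C)O[C@@H]2C(CO[Si](C)(C)C(C)(C)C)=C1I
F13 | step 12 | (4R,5S,6R) epimer of 11 | O=C1C(I)=C(CO[Si](C)(C)C(C)(C)C)[C@H]2OC(C)(C)O[C@H]2[C@H]1CC=C
F14 | step 12 | (4R,5S,6R) epimer of 13 | O=C1C(I)=C(CO[Si](C)(C)C(C)(C)C)[C@H]2OC(C)(C)O[C@H]2[C@H]1C/C=C(\C)C(=O)OC(C)(C)C
F15 | step 13 | 2-(trimethylsilyl)ethyl methacrylate | C=C(C)C(=O)OCC[Si](C)(C)C
F16 | step 13 | 2-(trimethylsilyl)ethyl ester analogue of 13 | O=C1C(I)=C(CO[Si](C)(C)C(C)(C)C)[C@H]2OC(C)(C)O[C@H]2[C@@H]1C/C=C(\C)C(=O)OCC[Si](C)(C)C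
F17 | step 13 | 2-(trimethylsilyl)ethyl ester analogue of 21 | CC(=O)O[C@H](C)CCC/C=C/C1=C(CO[Si](C)(C)C(C)(C)C)[C@H]2OC(C)(C)O[C@H]2[C@H](C/C=C(\C)C(=O)OCC[Si](C)(C)C)C1=O
F18 | step 13 | lithium dienolate of F17 | CC(=O)O[C@H](C)CCC/C=C/C1=C(CO[Si](C)(C)C(C)(C)C)[C@H]2OC(C)(C)O[C@H]2C(C/C=C(\C)C(=O)OCC[Si](C)(C)C)=C1O[Li]
F19 | step 13 | 2-(trimethylsilyl)ethyl ester analogue of 23 | CC(=O)O[C@H](C)CCC/C=C/C1=C(CO[Si](C)(C)C(C)(C)C)[C@H]2OC(C)(C)O[C@H]2[C@@H](C/C=C(\C)C(=O)OCC[Si](C)(C)C)C1=O
F20 | step 13 | 4,5-acetonide of pestallic acid J | CC(=O)O[C@H](C)CCC/C=C/C1=C(CO)[C@H]2OC(C)(C)O[C@H]2[C@@H](C/C=C(\C)C(=O)O)C1=O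
A1 | alternative 1 | protected dienyl cyclohexenol | CC(=O)O[C@H](C)CCC/C=C/C1=C(CO[Si](C)(C)C(C)(C)C)[C@H]2OC(C)(C)O[C@H]2[C@@H](C/C=C(\C)C(=O)OCC[Si](C)(C)C)[C@@H]1O
A2 | alternative 1 | acyclic 1,7-enyne precursor | C#C[C@@H](O)[C@H](C/C=C(\C)C(=O)OCC[Si](C)(C)C)[C@@H]1OC(C)(C)O[C@@H]1C(=C)CO[Si](C)(C)C(C)(C)C
A3 | alternative 2 | endo tricyclic cyclobutanone adduct | C1=C2COC(C)(C)O[C@H]2[C@H]3C(=O)C[C@H]3C1
A4 | alternative 2 | 2,2-dimethyl-5-vinyl-4H-1,3-dioxine | C=CC1=COC(C)(C)OC1
A5 | alternative 2 | cyclobutenone | O=C1C=CC1
A6 | alternative 3 | C5–C6 epoxyquinone | CC(=O)O[C@H](C)CCC/C=C/C1=C(CO[Si](C)(C)C(C)(C)C)C(=O)[C@H]2O[C@@]2(C/C=C(\C)C(=O)OCC[Si](C)(C)C)C1=O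
A7 | alternative 3 | trisubstituted benzoquinone | CC(=O)O[C@H](C)CCC/C=C/C1=C(CO[Si](C)(C)C(C)(C)C)C(=O)C=C(C/C=C(\C)C(=O)OCC[Si](C)(C)C)C1=O
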